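Retro-[4+2] across C1–C2 and C5–C10 opens rings A and B at once. Ring A is a cyclohexane whose C1–C10 edge carries the angular methyl and whose C2–C5 edge can be a diene once C4 holds only its CH2O arm; the C6–C9 bridge of ring B is the tether. Thermal intramolecular Diels–Alder reaction of triene 26, an acyclic C5=C4–C3=C2 diene linked through the C7 ketone and the C8 acetate to the isopropenyl group on the preformed oxolane carbon C9, closes both rings and sets C5 and C10. The C4 methyl follows by radical hydromethylation, the dihydrofuran by alkynol cycloisomerisation.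

Key step: step 16

Remark on the chemistry: labdane numbering (C1–C20) is used for the atoms of all intermediates; TBDPS = tert-butyldiphenylsilyl, TIPS = tri(propan-2-yl)silyl. Compounds 19, 20, 21, 22 and 24 are carried as mixtures of the two epimers at C7, the carbon that becomes the ketone in step 14.

Step 1
Reactants: 1 2-bromoprop-2-en-1-ol; 2 ethynyltri(propan-2-yl)silane
Product: 3 2-methylidene-4-(TIPS)but-3-yn-1-ol
Conditions: Pd(PPh3)2Cl2 (cat.), CuI (cat.), Et3N, THF, rt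
Reagents that add atoms: none
Why: Sonogashira coupling of a vinyl bromide with a terminal alkyne tolerates the free allylic alcohol and gives the enyne that holds C12–C16.

Step 2
Reactants: 3
Product: 4 [(2S)-2-(TIPS-ethynyl)oxiran-2-yl]methanol
Conditions: Ti(OiPr)4 (10 mol%), L-(+)-diethyl tartrate (12 mol%), t-BuOOH, 4 Å molecular sieves, CH2Cl2, −20 °C
Reagents that add atoms: tert-butyl hydroperoxide, CC(C)(C)OO
Why: Sharpless asymmetric epoxidation of a 2-substituted allylic alcohol, in which the L-(+)-tartrate ligand directs oxygen to the face that gives the (S)-epoxide; this sets C13, and the epoxide oxygen becomes O13.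

Step 3
Reactants: 4
Product: 5 TBDPS ether of 4, (2R)-2-(TBDPS-oxymethyl)-2-(TIPS-ethynyl)oxirane (same spatial arrangement at C13)
Conditions: TBDPSCl, imidazole, DMF, 0 °C to rt
Reagents that add atoms: tert-butyl(chloro)diphenylsilane, CC(C)(C)[Si](Cl)(c1ccccc1)c1ccccc1
Why: Standard silylation of the primary alcohol (the future C16 oxygen) with a group that survives organometallic, oxidative and thermal steps until step 18.

Step 4
Reactants: 5; 6 trimethyl(prop-1-yn-1-yl)silane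
Product: 9 (3S)-3-(TBDPS-oxymethyl)-1-(TIPS)hepta-1,6-diyn-3-ol, via 3-lithio-1-(trimethylsilyl)propyne 7 (not isolated), via trimethylsilyl-capped diynol 8 (not isolated)
Conditions: 6, n-BuLi, THF, −78 to 0 °C; then 5, DMPU, −78 °C to rt; then MeOH, K2CO3, rt
Reagents that add atoms: none
Why: The propargyl anion equivalent opens the 2,2-disubstituted epoxide by SN2 attack at its CH2 terminus (C12), so the C13–O bond and configuration are untouched, and methanolysis removes only the alkynyl trimethylsilyl group while the bulky TIPS alkyne stays.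

Step 5
Reactants: 9
Product: 10 (6S)-6-(TBDPS-oxymethyl)-8-(TIPS)octa-2,7-diyne-1,6-diol
Conditions: n-BuLi (2.2 equiv), THF, −78 °C; (CH2O)n, −78 °C to rt
Reagents that add atoms: formaldehyde (from paraformaldehyde), C=O
Why: The lithium acetylide of the alkoxide–acetylide dianion adds to formaldehyde and gives the propargylic alcohol (C7) needed to direct the next step.

Step 6
Reactants: 10
Product: 12 (2Z,6S)-3-iodo-2-methyl-6-(TBDPS-oxymethyl)-8-(TIPS)oct-2-en-7-yne-1,6-diol, via vinylmagnesium chelate 11 (not isolated)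
Conditions: MeMgBr (excess), CuI (10 mol%), THF, 0 °C to rt; then I2, −78 to 0 °C
Reagents that add atoms: methylmagnesium bromide, C[Mg]Br; iodine, II
Why: Copper-catalysed anti-carbomagnesiation of the propargylic alkoxide puts the methyl (C17) on C8 and magnesium on C9 in a five-membered chelate, so iodinolysis gives the iodide cis to CH2OH; the second alkyne is shielded by its TIPS group.

Step 7
Reactants: 12; 13 4,4,5,5-tetramethyl-2-(prop-1-en-2-yl)-1,3,2-dioxaborolane
Product: 14 (2Z,6S)-2-methyl-3-(prop-1-en-2-yl)-6-(TBDPS-oxymethyl)-8-(TIPS)oct-2-en-7-yne-1,6-diol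
Conditions: Pd(dppf)Cl2 (cat.), K3PO4, THF/H2O, 60 °C
Reagents that add atoms: none
Why: Suzuki–Miyaura coupling proceeds with retention of alkene geometry and places the isopropenyl group (C10, C1, C20) cis to C7 and C11 cis to C17.

Step 8
Reactants: 14
Product: 16 (2S)-2-[(2S,5S)-5-(TBDPS-oxymethyl)-2-(prop-1-en-2-yl)-5-(TIPS-ethynyl)oxolan-2-yl]propane-1,2-diol, via (2S,3R)-8,9-epoxy alcohol 15 (not isolated)
Conditions: Ti(OiPr)4 (20 mol%), L-(+)-diethyl tartrate (24 mol%), t-BuOOH, 4 Å molecular sieves, CH2Cl2, −25 °C, then 0 °C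
Reagents that add atoms: tert-butyl hydroperoxide, CC(C)(C)OO
Why: Sharpless asymmetric epoxidation sets C8 and the epoxide face, and the titanium-bound 2,3-epoxy alcohol is then opened at C3 (the allylic C9) by the tertiary C13 hydroxyl in a 5-exo attack with inversion, which sets C9 and leaves the C8 oxygen as the tertiary alcohol.

Step 9
Reactants: 16
Product: 17 (2R)-2-hydroxy-2-[(2S,5S)-5-(TBDPS-oxymethyl)-2-(prop-1-en-2-yl)-5-(TIPS-ethynyl)oxolan-2-yl]propanal
Conditions: SO3·pyridine, DMSO, Et3N, CH2Cl2, 0 °C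
Reagents that add atoms: none
Why: Parikh–Doering oxidation converts only the primary alcohol (C7), and the aldehyde has no α-hydrogen, so C8 cannot epimerise.

Step 10
Reactants: 17; 18 4,4,5,5-tetramethyl-2-(propa-1,2-dien-1-yl)-1,3,2-dioxaborolane
Product: 19 (2S)-2-[(2S,5S)-5-(TBDPS-oxymethyl)-2-(prop-1-en-2-yl)-5-(TIPS-ethynyl)oxolan-2-yl]hex-5-yne-2,3-diol (both epimers at C3 of the hexyne chain, labdane C7)
Conditions: toluene, rt; aqueous work-up
Reagents that add atoms: none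
Why: Allenylboration of the aldehyde (SE2′) gives only the homopropargylic alcohol and so adds C6, C5 and C4; the new carbinol centre C7 is not controlled and is removed in step 14.

Step 11
Reactants: 19
Product: 21 (2S)-7-(TBDPS-oxy)-2-[(2S,5S)-5-(TBDPS-oxymethyl)-2-(prop-1-en-2-yl)-5-(TIPS-ethynyl)oxolan-2-yl]hept-5-yne-2,3-diol (C7 epimers), via propargylic triol 20 (not isolated)
Conditions: n-BuLi (3.2 equiv), THF, −78 °C; (CH2O)n, to 0 °C; then TBDPSCl (1.0 equiv), 0 °C
Reagents that add atoms: formaldehyde (from paraformaldehyde), C=O; tert-butyl(chloro)diphenylsilane, CC(C)(C)[Si](Cl)(c1ccccc1)c1ccccc1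
Why: The acetylide adds to formaldehyde to give C19, and of the three lithium alkoxides only the unhindered primary propargylic one is silylated by the bulky chlorosilane.

Step 12
Reactants: 21
Product: 22 (2S,5E)-7-(TBDPS-oxy)-6-(tributylstannyl)-2-[(2S,5S)-5-(TBDPS-oxymethyl)-2-(prop-1-en-2-yl)-5-(TIPS-ethynyl)oxolan-2-yl]hept-5-ene-2,3-diol (C7 epimers)
Conditions: Bu3SnH, Mo(CO)3(CNtBu)3 (cat.), hydroquinone, THF, 55 °C
Reagents that add atoms: tributyltin hydride, CCCC[SnH](CCCC)CCCC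
Why: Molybdenum-isonitrile-catalysed syn hydrostannation of a propargylic ether delivers tin to the carbon next to the oxygenated CH2 (C4) and hydrogen to C5 on the same side.

Step 13
Reactants: 22; 23 bromoethene
Product: 24 (2S,5Z)-6-(TBDPS-oxymethyl)-2-[(2S,5S)-5-(TBDPS-oxymethyl)-2-(prop-1-en-2-yl)-5-(TIPS-ethynyl)oxolan-2-yl]octa-5,7-diene-2,3-diol (C7 epimers)
Conditions: Pd2(dba)3 (cat.), AsPh3, CuI (cat.), NMP, 40 °C
Reagents that add atoms: none
Why: Stille coupling with retention at C4 adds C3 and C2 and gives the diene with C6 trans to the new vinyl group, the outside position needed for cycloaddition.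

Step 14
Reactants: 24
Product: 25 (2R,5Z)-2-hydroxy-6-(TBDPS-oxymethyl)-2-[(2S,5S)-5-(TBDPS-oxymethyl)-2-(prop-1-en-2-yl)-5-(TIPS-ethynyl)oxolan-2-yl]octa-5,7-dien-3-one
Conditions: Dess–Martin periodinane, NaHCO3, CH2Cl2, 0 °C
Reagents that add atoms: none
Why: Buffered Dess–Martin oxidation converts the secondary C7 alcohol of both epimers into the one ketone, leaves the tertiary C8 hydroxyl alone and avoids the base that would move the C4=C5 bond into conjugation.

Step 15
Reactants: 25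
Product: 26 (2R,5Z)-3-oxo-6-(TBDPS-oxymethyl)-2-[(2S,5S)-5-(TBDPS-oxymethyl)-2-(prop-1-en-2-yl)-5-(TIPS-ethynyl)oxolan-2-yl]octa-5,7-dien-2-yl acetate
Conditions: Ac2O, DMAP, Et3N, CH2Cl2, 0 °C to rt
Reagents that add atoms: acetic anhydride, CC(=O)OC(C)=O
Why: DMAP-catalysed acylation of the tertiary α-ketol installs the C8 acetate while the chain is still acyclic and this hydroxyl is the only free one.

Step 16
Reactants: 26
Product: 27 8β-acetoxy-9α,13-epoxy-7-oxo-labd-3-ene core with 19-O-TBDPS, 16-O-TBDPS and a TIPS-ethynyl group on C13 (5α-H, 10β-CH3, 8α-CH3; C8, C9, C13 as in 26)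
Conditions: 1,2-dichlorobenzene (0.01 M), BHT (cat.), 180 °C, sealed tube
Reagents that add atoms: none
Why: Concerted but asynchronous thermal [4+2] cycloaddition (type 1 intramolecular Diels–Alder reaction) in which the 1,1-disubstituted alkene C1=C10 adds across the termini C2 and C5 of the diene; the closest known reaction type is the thermal cyclisation of unactivated 1,7,9-decatrienes to angularly methylated octalins. Ring A is closed as the cyclohexene itself by both new bonds, and ring B is closed in the fused mode by the C5–C10 bond through the four-atom tether C6–C9, whose two quaternary carbons (C8, C9) and sp2 carbon C7 preorganise the chain (Thorpe–Ingold effect). C10 and C5 are set together: the anti (tether-exo) transition state places the small C20 methyl, not the fully substituted C9, under the diene next to the C4 silyloxymethyl arm and so should give the trans ring fusion (10β-CH3, 5α-H). The π-face is chosen by C8 and C9: in the chair-like tether the C11 methylene and the C17 methyl are equatorial and O13 and the acetate axial, whereas attack on the other face would force C17 and C11 axial with a syn-diaxial C17/C20 clash. The step therefore needs fused over bridged regiochemistry (secured by tether length), trans over cis fusion and one π-face (both secured by the stereocentres made in step 8), and it must outrun enolisation of the β,γ-unsaturated ketone, for which base-free conditions with a radical inhibitor are chosen.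

Step 17
Reactants: 27
Product: 29 8β-acetoxy-9α,13-epoxy-7-oxo-labdane with 4α-CH3, 4β-CH2OTBDPS, 16-O-TBDPS and a TIPS-ethynyl group on C13, via sulfonylhydrazide adduct 28 (not isolated)
Conditions: Fe(acac)3 (30 mol%), PhSiH3, aqueous formaldehyde, octane-1-sulfonohydrazide (hydrazone formed in situ), MeOH/THF, rt; then MeOH, 60 °C
Reagents that add atoms: formaldehyde, C=O
Why: Mukaiyama-type iron-hydride hydrogen-atom transfer puts H on C3 and gives the tertiary C4 radical, which adds to the formaldehyde sulfonylhydrazone from the α-face (the β-face is blocked by the syn-axial C20 methyl); loss of sulfinate and N2 on warming leaves the 4α-methyl group and the 4β-CH2O arm.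

Step 18
Reactants: 29
Product: 30 8β-acetoxy-9α,13-epoxy-13-ethynyl-16,19-dihydroxy-14,15-dinor-labdan-7-one (C13 as in 29)
Conditions: TBAF, AcOH, THF, 0 °C to 40 °C
Reagents that add atoms: none
Why: Fluoride cleaves both TBDPS ethers and the alkynyl C–Si bond in one operation, and the acetic acid buffer protects the hindered tertiary acetate.

Step 19
Reactants: 30
Product: 31 target, (4S,5S,8R,9S,10S,13S)-8-acetoxy-9,13:15,16-diepoxy-19-hydroxylabd-14-en-7-one
Conditions: Mo(CO)6 (30 mol%, pre-irradiated at 350 nm with Et3N), Et3N, Et2O, rt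
Reagents that add atoms: none
Why: Molybdenum-vinylidene cycloisomerisation of a but-3-yn-1-ol: the C16 hydroxyl adds to the terminal alkyne carbon (C15) in the endo mode and gives the 2,3-dihydrofuran under basic, non-acidic conditions, so the acid-labile spiro enol ether is formed last and no stereocentre is touched.

Compound list
1 | 2-bromoprop-2-en-1-ol | OCC(Br)=C | starting material
2 | ethynyltri(propan-2-yl)silane | C#C[Si](C(C)C)(C(C)C)C(C)C | starting material
3 | 2-methylidene-4-(TIPS)but-3-yn-1-ol | OCC(=C)C#C[Si](C(C)C)(C(C)C)C(C)C | intermediate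
4 | [(2S)-2-(TIPS-ethynyl)oxiran-2-yl]methanol | OC[C@@]1(C#C[Si](C(C)C)(C(C)C)C(C)C)CO1 | intermediate
5 | (2R)-2-(TBDPS-oxymethyl)-2-(TIPS-ethynyl)oxirane | CC(C)(C)[Si](c1ccccc1)(c1ccccc1)OC[C@@]2(C#C[Si](C(C)C)(C(C)C)C(C)C)CO2 | intermediate
6 | trimethyl(prop-1-yn-1-yl)silane | CC#C[Si](C)(C)C | starting material
7 | 3-lithio-1-(trimethylsilyl)propyne (not isolated) | [Li]CC#C[Si](C)(C)C | intermediate
8 | (3S)-3-(TBDPS-oxymethyl)-1-(TIPS)-7-(trimethylsilyl)hepta-1,6-diyn-3-ol (not isolated) | C[Si](C)(C)C#CCC[C@](O)(C#C[Si](C(C)C)(C(C)C)C(C)C)CO[Si](c1ccccc1)(c1ccccc1)C(C)(C)C | intermediate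
9 | (3S)-3-(TBDPS-oxymethyl)-1-(TIPS)hepta-1,6-diyn-3-ol | C#CCC[C@](O)(C#C[Si](C(C)C)(C(C)C)C(C)C)CO[Si](c1ccccc1)(c1ccccc1)C(C)(C)C | intermediate
10 | (6S)-6-(TBDPS-oxymethyl)-8-(TIPS)octa-2,7-diyne-1,6-diol | OCC#CCC[C@](O)(C#C[Si](C(C)C)(C(C)C)C(C)C)CO[Si](c1ccccc1)(c1ccccc1)C(C)(C)C | intermediate
11 | vinylmagnesium chelate from 10 (CH3 on C8, MgBr on C9 cis to the CH2O group; not isolated) | Br[Mg]OC/C(C)=C(/CC[C@](O[Mg]Br)(C#C[Si](C(C)C)(C(C)C)C(C)C)CO[Si](c1ccccc1)(c1ccccc1)C(C)(C)C)[Mg]Br | intermediate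
12 | (2Z,6S)-3-iodo-2-methyl-6-(TBDPS-oxymethyl)-8-(TIPS)oct-2-en-7-yne-1,6-diol | OC/C(C)=C(/CC[C@](O)(C#C[Si](C(C)C)(C(C)C)C(C)C)CO[Si](c1ccccc1)(c1ccccc1)C(C)(C)C)I | intermediate
13 | 4,4,5,5-tetramethyl-2-(prop-1-en-2-yl)-1,3,2-dioxaborolane | CC(=C)B1OC(C)(C)C(C)(C)O1 | starting material
14 | (2Z,6S)-2-methyl-3-(prop-1-en-2-yl)-6-(TBDPS-oxymethyl)-8-(TIPS)oct-2-en-7-yne-1,6-diol | OC/C(C)=C(/CC[C@](O)(C#C[Si](C(C)C)(C(C)C)C(C)C)CO[Si](c1ccccc1)(c1ccccc1)C(C)(C)C)C(C)=C | intermediate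
15 | (2S,3R)-8,9-epoxy alcohol of 14 (not isolated) | OC[C@]1(C)O[C@]1(CC[C@](O)(C#C[Si](C(C)C)(C(C)C)C(C)C)CO[Si](c2ccccc2)(c2ccccc2)C(C)(C)C)C(C)=C | intermediate
16 | (2S)-2-[(2S,5S)-5-(TBDPS-oxymethyl)-2-(prop-1-en-2-yl)-5-(TIPS-ethynyl)oxolan-2-yl]propane-1,2-diol | OC[C@](C)(O)[C@@]1(C(C)=C)CC[C@](C#C[Si](C(C)C)(C(C)C)C(C)C)(CO[Si](c2ccccc2)(c2ccccc2)C(C)(C)C)O1 | intermediate
17 | (2R)-2-hydroxy-2-[(2S,5S)-5-(TBDPS-oxymethyl)-2-(prop-1-en-2-yl)-5-(TIPS-ethynyl)oxolan-2-yl]propanal | O=C[C@](C)(O)[C@@]1(C(C)=C)CC[C@](C#C[Si](C(C)C)(C(C)C)C(C)C)(CO[Si](c2ccccc2)(c2ccccc2)C(C)(C)C)O1 | intermediate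
18 | 4,4,5,5-tetramethyl-2-(propa-1,2-dien-1-yl)-1,3,2-dioxaborolane | C=C=CB1OC(C)(C)C(C)(C)O1 | starting material
19 | (2S)-2-[(2S,5S)-oxolan-2-yl as in 16]hex-5-yne-2,3-diol (C7 epimers) | C#CCC(O)[C@](C)(O)[C@@]1(C(C)=C)CC[C@](C#C[Si](C(C)C)(C(C)C)C(C)C)(CO[Si](c2ccccc2)(c2ccccc2)C(C)(C)C)O1 | intermediate
20 | (6S)-6-[(2S,5S)-oxolan-2-yl as in 16]hept-2-yne-1,5,6-triol (C7 epimers; not isolated) | OCC#CCC(O)[C@](C)(O)[C@@]1(C(C)=C)CC[C@](C#C[Si](C(C)C)(C(C)C)C(C)C)(CO[Si](c2ccccc2)(c2ccccc2)C(C)(C)C)O1 | intermediate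
21 | (2S)-7-(TBDPS-oxy)-2-[(2S,5S)-oxolan-2-yl as in 16]hept-5-yne-2,3-diol (C7 epimers) | CC(C)(C)[Si](c1ccccc1)(c1ccccc1)OCC#CCC(O)[C@](C)(O)[C@@]2(C(C)=C)CC[C@](C#C[Si](C(C)C)(C(C)C)C(C)C)(CO[Si](c3ccccc3)(c3ccccc3)C(C)(C)C)O2 | intermediate
22 | (2S,5E)-7-(TBDPS-oxy)-6-(tributylstannyl)-2-[(2S,5S)-oxolan-2-yl as in 16]hept-5-ene-2,3-diol (C7 epimers) | CC(C)(C)[Si](c1ccccc1)(c1ccccc1)OC/C([Sn](CCCC)(CCCC)CCCC)=C\CC(O)[C@](C)(O)[C@@]2(C(C)=C)CC[C@](C#C[Si](C(C)C)(C(C)C)C(C)C)(CO[Si](c3ccccc3)(c3ccccc3)C(C)(C)C)O2 | intermediate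
23 | bromoethene | C=CBr | starting material
24 | (2S,5Z)-6-(TBDPS-oxymethyl)-2-[(2S,5S)-oxolan-2-yl as in 16]octa-5,7-diene-2,3-diol (C7 epimers) | CC(C)(C)[Si](c1ccccc1)(c1ccccc1)OC/C(C=C)=C\CC(O)[C@](C)(O)[C@@]2(C(C)=C)CC[C@](C#C[Si](C(C)C)(C(C)C)C(C)C)(CO[Si](c3ccccc3)(c3ccccc3)C(C)(C)C)O2 | intermediate
25 | (2R,5Z)-2-hydroxy-6-(TBDPS-oxymethyl)-2-[(2S,5S)-oxolan-2-yl as in 16]octa-5,7-dien-3-one | CC(C)(C)[Si](c1ccccc1)(c1ccccc1)OC/C(C=C)=C\CC(=O)[C@](C)(O)[C@@]2(C(C)=C)CC[C@](C#C[Si](C(C)C)(C(C)C)C(C)C)(CO[Si](c3ccccc3)(c3ccccc3)C(C)(C)C)O2 | intermediate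
26 | (2R,5Z)-3-oxo-6-(TBDPS-oxymethyl)-2-[(2S,5S)-oxolan-2-yl as in 16]octa-5,7-dien-2-yl acetate | CC(C)(C)[Si](c1ccccc1)(c1ccccc1)OC/C(C=C)=C\CC(=O)[C@](C)(OC(C)=O)[C@@]2(C(C)=C)CC[C@](C#C[Si](C(C)C)(C(C)C)C(C)C)(CO[Si](c3ccccc3)(c3ccccc3)C(C)(C)C)O2 | intermediate
27 | trans-fused cycloadduct: 8β-acetoxy-9α,13-epoxy-7-oxo-labd-3-ene core, 19-O-TBDPS, 16-O-TBDPS, TIPS-ethynyl on C13 | CC(=O)O[C@@]1(C)C(=O)C[C@H]2C(CO[Si](c3ccccc3)(c3ccccc3)C(C)(C)C)=CCC[C@]2(C)[C@@]12CC[C@](C#C[Si](C(C)C)(C(C)C)C(C)C)(CO[Si](c3ccccc3)(c3ccccc3)C(C)(C)C)O2 | intermediate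
28 | C4 adduct of 27 carrying CH2NHNHSO2-octyl on the α-face (not isolated) | CC(=O)O[C@@]1(C)C(=O)C[C@H]2[C@@](CNNS(=O)(=O)CCCCCCCC)(CO[Si](c3ccccc3)(c3ccccc3)C(C)(C)C)CCC[C@]2(C)[C@@]12CC[C@](C#C[Si](C(C)C)(C(C)C)C(C)C)(CO[Si](c3ccccc3)(c3ccccc3)C(C)(C)C)O2 | intermediate
29 | 4α-methyl-4β-(TBDPS-oxymethyl) labdane, otherwise as 27 with C3 saturated | CC(=O)O[C@@]1(C)C(=O)C[C@H]2[C@@](C)(CO[Si](c3ccccc3)(c3ccccc3)C(C)(C)C)CCC[C@]2(C)[C@@]12CC[C@](C#C[Si](C(C)C)(C(C)C)C(C)C)(CO[Si](c3ccccc3)(c3ccccc3)C(C)(C)C)O2 | intermediate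
30 | 8β-acetoxy-9α,13-epoxy-13-ethynyl-16,19-dihydroxy-14,15-dinor-labdan-7-one | CC(=O)O[C@@]1(C)C(=O)C[C@H]2[C@@](C)(CO)CCC[C@]2(C)[C@@]12CC[C@](C#C)(CO)O2 | intermediate
31 | (4S,5S,8R,9S,10S,13S)-8-acetoxy-9,13:15,16-diepoxy-19-hydroxylabd-14-en-7-one (CNP0239339.2) | CC(=O)O[C@@]1(C)C(=O)C[C@H]2[C@@](C)(CO)CCC[C@]2(C)[C@@]12CC[C@@]1(C=COC1)O2 | target

Total step count: 19. Longest linear sequence: 19 steps (from 1).

Steps most likely to fail

Step 16. The cycloaddition of the unactivated, neopentyl-type 1,1-disubstituted alkene may be too slow at temperatures the substrate tolerates; double-bond migration toward the C7 ketone or thermal loss of acetic acid may then win, and the cis-fused transition state may also compete. The fallback turns the diene into an inverse-electron-demand 2-formyl diene; it sets out from 19 and comes back at 27. Diol 19 is capped with TMSCl/imidazole as the bis(trimethylsilyl) ether F1. Its lithium acetylide (n-BuLi) is acylated with ClCO2Me, and citric acid/MeOH work-up frees the diol to give the ynoate F2. Pd(PPh3)4-catalysed syn addition of Bu3SnH puts tin on the ester-bearing carbon C4 and gives the α-stannyl enoate F3, and Stille coupling with 23 gives the dienoate F4. i-Bu2AlH reduces the ester to the dienyl triol F5, and Dess–Martin periodinane oxidises both the allylic primary and the secondary alcohol to the keto enal F6. Ac2O/DMAP gives its acetate F7. The electron-poor 2-formyl diene should add the electron-rich 1,1-dialkyl alkene in toluene at or below 80 °C through the same chair transition state to give the enal cycloadduct F8. NaBH4 at −78 °C reduces the aldehyde in preference to the hindered ketone to the allylic alcohol F9, and TBDPSCl/imidazole returns 27.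

Step 12. Tin may be delivered to C5 as well as C4, because the bulky silyl ether weakens the directing effect of the propargylic oxygen, and the regioisomers would be hard to separate. The fallback uses a free hydroxyl as the directing group and silylates afterwards; it sets out from 20 (step 11 stopped after the formaldehyde addition and the triol isolated) and comes back at 22. Pd(PPh3)2Cl2-catalysed hydrostannation of the free primary propargylic alcohol, which directs tin to the proximal carbon, gives the stannyl triol F10, and TBDPSCl/imidazole silylates its primary allylic hydroxyl to give 22.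

Step 15. Acylation of the crowded tertiary hydroxyl may be slower than base-mediated migration of the C4=C5 double bond into conjugation with the ketone. The fallback reverses the order of events; it sets out from 25 and comes back at 27. Heating 25 under the conditions of step 16 gives the ketol cycloadduct F11. Once the tertiary allylic ether and the skipped dienone are gone, the tertiary hydroxyl is acetylated under Lewis-acid catalysis (Ac2O, Sc(OTf)3 cat., MeCN, −20 °C) to give 27.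

Further compounds
F1 | step 16 | bis(trimethylsilyl) ether of 19 | C#CCC(O[Si](C)(C)C)[C@](C)(O[Si](C)(C)C)[C@@]1(C(C)=C)CC[C@](C#C[Si](C(C)C)(C(C)C)C(C)C)(CO[Si](c2ccccc2)(c2ccccc2)C(C)(C)C)O1
F2 | step 16 | methyl ynoate diol (CO2CH3 on C4) | COC(=O)C#CCC(O)[C@](C)(O)[C@@]1(C(C)=C)CC[C@](C#C[Si](C(C)C)(C(C)C)C(C)C)(CO[Si](c2ccccc2)(c2ccccc2)C(C)(C)C)O1
F3 | step 16 | methyl (E)-α-stannyl enoate diol | COC(=O)/C([Sn](CCCC)(CCCC)CCCC)=C\CC(O)[C@](C)(O)[C@@]1(C(C)=C)CC[C@](C#C[Si](C(C)C)(C(C)C)C(C)C)(CO[Si](c2ccccc2)(c2ccccc2)C(C)(C)C)O1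
F4 | step 16 | methyl (Z)-2-vinyl enoate diol (dienoate) | COC(=O)/C(C=C)=C\CC(O)[C@](C)(O)[C@@]1(C(C)=C)CC[C@](C#C[Si](C(C)C)(C(C)C)C(C)C)(CO[Si](c2ccccc2)(c2ccccc2)C(C)(C)C)O1
F5 | step 16 | dienyl triol (free C19, C7 and C8 hydroxyls) | OC/C(C=C)=C\CC(O)[C@](C)(O)[C@@]1(C(C)=C)CC[C@](C#C[Si](C(C)C)(C(C)C)C(C)C)(CO[Si](c2ccccc2)(c2ccccc2)C(C)(C)C)O1
F6 | step 16 | keto enal (C7 ketone, C19 aldehyde, free C8 hydroxyl) | O=C/C(C=C)=C\CC(=O)[C@](C)(O)[C@@]1(C(C)=C)CC[C@](C#C[Si](C(C)C)(C(C)C)C(C)C)(CO[Si](c2ccccc2)(c2ccccc2)C(C)(C)C)O1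
F7 | step 16 | keto enal acetate (2-formyl diene) | O=C/C(C=C)=C\CC(=O)[C@](C)(OC(C)=O)[C@@]1(C(C)=C)CC[C@](C#C[Si](C(C)C)(C(C)C)C(C)C)(CO[Si](c2ccccc2)(c2ccccc2)C(C)(C)C)O1
F8 | step 16 | enal cycloadduct (C19 aldehyde on the C3=C4 alkene) | CC(=O)O[C@@]1(C)C(=O)C[C@H]2C(C=O)=CCC[C@]2(C)[C@@]12CC[C@](C#C[Si](C(C)C)(C(C)C)C(C)C)(CO[Si](c3ccccc3)(c3ccccc3)C(C)(C)C)O2
F9 | step 16 | allylic alcohol cycloadduct (free C19 hydroxyl) | CC(=O)O[C@@]1(C)C(=O)C[C@H]2C(CO)=CCC[C@]2(C)[C@@]12CC[C@](C#C[Si](C(C)C)(C(C)C)C(C)C)(CO[Si](c3ccccc3)(c3ccccc3)C(C)(C)C)O2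
F10 | step 12 | stannyl triol (tin on C4, free C19 hydroxyl) | OC/C([Sn](CCCC)(CCCC)CCCC)=C\CC(O)[C@](C)(O)[C@@]1(C(C)=C)CC[C@](C#C[Si](C(C)C)(C(C)C)C(C)C)(CO[Si](c2ccccc2)(c2ccccc2)C(C)(C)C)O1
F11 | step 15 | ketol cycloadduct (27 with free 8β-hydroxyl) | O[C@@]1(C)C(=O)C[C@H]2C(CO[Si](c3ccccc3)(c3ccccc3)C(C)(C)C)=CCC[C@]2(C)[C@@]12CC[C@](C#C[Si](C(C)C)(C(C)C)C(C)C)(CO[Si](c3ccccc3)(c3ccccc3)C(C)(C)C)O2
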